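The constants of the second step return catalyst intermediate B to substrate at 36.0 min⁻¹, faster than the third step carries it on at 16 min⁻¹, so the cycle has to be reckoned whole.

    coupling partner + free catalyst → catalyst intermediate A (k1 = 270 M⁻¹ min⁻¹, Ea1 = 55.0 kJ mol⁻¹)
    substrate + catalyst intermediate A ⇌ catalyst intermediate B (K2 = 25 M⁻¹, k2 = 900 M⁻¹ min⁻¹, Ea2 = 50.0 kJ mol⁻¹, ΔH2 = 10.0 kJ mol⁻¹)
    catalyst intermediate B → free catalyst + product (k3 = 16 min⁻¹, Ea3 = 78.0 kJ mol⁻¹)
    (constants at 35 °C)

- Wednesday's: substrate 17 mM; coupling partner 25.5 mM; free catalyst 0.17 mM; temperature 65 °C; time 30 min
- Friday's: substrate 17 mM; coupling partner 25.5 mM; free catalyst 0.17 mM; temperature 35 °C; time 30 min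

- the flask with the highest amount of product, in percent of the substrate charged ("all alike" if they lie within 1.5 percentage points) (Wednesday's / Friday's / all alike)
- final product, as a percentage of the substrate charged, in Wednesday's
- final product, as a percentage of the substrate charged, in Friday's

- all constants are for 35 °C and move with temperature by the activation energies and enthalpies

1. The rule. With the intermediates steady, a catalyst centre passes three waits per round. Free catalyst waits the reciprocal of first-step constant times [coupling partner], 0.145 min at Friday's start. Catalyst intermediate A waits the reciprocal of second-step constant times [substrate], stretched by 3.25 for the returns, 0.212 min. Catalyst intermediate B waits 0.0625 min. Their sum, 0.420 min, is the turnover time, the minutes per round. Each wait's share of it is the share of catalyst standing in that form, and the cycle runs at the charged [free catalyst] over the turnover time, 0.405 mM min⁻¹ in Friday's at the start.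

2. Time. Substrate is the limiting reagent. At a quarter conversion Friday's turnover time is 0.520 min, which puts half conversion at about 26.0 min. The remaining minutes, at 0.705 min per round, put Friday's by this reckoning at about 55.7%.

3. Temperature. Logarithms of the speed-up factors from 35 °C to 65 °C scale with activation energy: 0.827 decades for the first step, 1.17 for the third, 0.602 for the return. Wednesday's turnover time starts at 0.0444 min, so by this reckoning its half conversion falls near 2.75 min. Its 30 min is 10.9 times that span, so Wednesday's should end well ahead of Friday's.

4. Coupling partner. Charging 100 mM to Friday's recipe brings the turnover time at the start down to 0.312 min, so the percentage should rise.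

5. Substrate. Charging 29 mM to Friday's recipe brings the turnover time at the start to 0.332 min, but each percent of that larger charge then takes 1.35 times as long as in Friday's, so the percentage should fall.

The forecast gives Wednesday's, 99.9% and 54%, with “Wednesday's flask runs essentially to completion”, and its Friday's figure lies below the reckoning here.

Wednesday's holds the most product, >99.9% against 54.3% in Friday's; the neighbour charged with 29 mM of substrate ends at 41.6%. At the end of Friday's, [substrate] of 7.76 mM and [coupling partner] of 16.2 mM put the turnover time at 0.757 min, 1.80 times its start, with the second wait 61.5% of it; catalyst intermediate A stands at 61.4%. In the neighbour charged with 100 mM of coupling partner, which ends at 66.4% product, the same sum from its end amounts gives that wait 85.9%, and catalyst intermediate A stands at 85.8%.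

The rate constants are those of an exercise; no experiment stands behind them.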